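**Plan**

1. Retrosynthesis: the central cyclohexene (C2–C1=C10–C14–C15'–C4') is cut at C2–C4' (aldol) and at C10–C14 (vinyl–alkyl coupling). This is a [3+3] union of a 14-nor upper half (2,3-dione, C10 enol triflate) with a lower half that carries ICH2CH2 on a C3'=C4' silyl enol ether.
2. Enabling feature: C2 is both an α-ketol carbon (next to C3=O) and the β-hydroxy carbon of the C3' ketone through spiro C4', and C10 is a vinylic ring carbon (C1=C10) bearing the C14 methylene. C2 can therefore be the electrophilic carbonyl of a 1,2-dione and C10 an enol triflate.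
3. Forward: dehydrocostus lactone supplies both 5-7-5 tricycles. Its C7 is inverted first (epoxide, butenolide, retro-ene transposition), C3 is oxidised, then the route branches.
4. Lower half: directed cyclopropanation, oxidation, silyl iodide ring opening. Upper half: ozonolytic excision of C14, dehydrogenation, reductive enol triflation, C2 oxidation.
5. Last step: zinc insertion, Negishi coupling and intramolecular Mukaiyama aldol in one flask close the only new ring and give the target.
6. Stereochemistry: C1', C5, C5', C6, C6' come from dehydrocostus lactone; C7 and C7' from face-selective hydrogen delivery in the diazene retro-ene step; C4' and C2 are set in the key step.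

Key step: step 13

Remark: as drawn, both lactones of the target are cis-fused (H-6/H-7 and H-6'/H-7' cis), i.e. 7-epi relative to commercial dehydrocostus lactone, so C7 is inverted once (steps 1–3) before the route branches.

Numbering: guaiane locants (lactone C12(=O)–O–C6; exocyclic carbons C13, C14, C15). α is the face of H-5 (and of H-1', H-5' in the lower half). Primed locants are used for the lower half from compound 8 on. Ring A is the cyclopentane C1–C5 of the upper half.

**Step 1**
Reactants: 1 dehydrocostus lactone
Product: 2 11α,13-epoxide of dehydrocostus lactone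
Conditions: t-BuOOH, DBU, CH2Cl2, 0 → 23 °C
Reagents that add atoms: tert-butyl hydroperoxide, CC(C)(C)OO
Why: Weitz–Scheffer nucleophilic epoxidation, in which the peroxide anion adds only to the electron-poor C11=C13 alkene and the enolate closes on oxygen from the less hindered H-7 face, so the epoxide oxygen should sit syn to H-7 (this C11 centre is erased in step 2).

**Step 2**
Reactants: 2 11α,13-epoxide of dehydrocostus lactone
Product: 3 13-hydroxy-7(11)-butenolide
Conditions: Et2AlCl, lithium 2,2,6,6-tetramethylpiperidide, toluene, 0 °C; aq. potassium sodium tartrate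
Reagents that add atoms: none
Why: Aluminium amide-promoted epoxide-to-allylic-alcohol isomerisation, in which the amide on the epoxide-bound aluminium removes the only β-hydrogen (H-7, syn) as the C11–O bond breaks, giving the conjugated tetrasubstituted butenolide with a C13 carbinol and erasing the unwanted C7 configuration.

**Step 3**
Reactants: 3 13-hydroxy-7(11)-butenolide
Product: 6 7-epi-dehydrocostus lactone, via sulfonylhydrazide adduct 4 (not isolated), via allylic diazene 5 (not isolated)
Conditions: 2-nitrobenzenesulfonylhydrazide, PPh3, diethyl azodicarboxylate, THF/N-methylmorpholine, −30 °C; then 23 °C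
Reagents that add atoms: none
Why: Reductive 1,3-transposition of a primary allylic alcohol (Mitsunobu N-alkylation, loss of sulfinic acid, then sigmatropic retro-ene loss of N2 from the diazene) moves the alkene to C11=C13 and delivers hydrogen to C7; because C5 lies on the α face at C6, the seven-membered ring folds under the planar butenolide and hydrogen should arrive on the open β face, cis to H-6, giving the cis-fused lactone (7R).

**Step 4**
Reactants: 6 7-epi-dehydrocostus lactone
Product: 7 3α-hydroxy-7-epi-dehydrocostus lactone
Conditions: SeO2 (0.5 equiv), t-BuOOH, CH2Cl2, 23 °C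
Reagents that add atoms: tert-butyl hydroperoxide, CC(C)(C)OO (terminal oxidant; the oxygen is relayed by selenium dioxide, O=[Se]=O)
Why: SeO2/t-BuOOH allylic hydroxylation (ene reaction then 2,3-sigmatropic shift) at the C3 methylene next to the C4 exocyclic alkene, the position oxidised in the parent lactone; the C3 configuration (α expected) is irrelevant because C3 becomes a ketone in steps 6 and 8.

**Step 5**
Reactants: 7 3α-hydroxy-7-epi-dehydrocostus lactone
Product: 8 spirocyclopropyl carbinol
Conditions: Et2Zn, CH2I2, CH2Cl2, −10 → 0 °C
Reagents that add atoms: diiodomethane, ICI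
Why: Simmons–Smith cyclopropanation (Furukawa variant) directed by the zinc alkoxide of the allylic C3' hydroxyl, so the C4'=C15' alkene should react ahead of the undirected C10'=C14' alkene while the electron-poor lactone methylene is inert; the spiro carbon is not a stereocentre.

**Step 6**
Reactants: 8 spirocyclopropyl carbinol
Product: 9 spirocyclopropyl ketone
Conditions: Dess–Martin periodinane, CH2Cl2, 23 °C
Reagents that add atoms: none
Why: Dess–Martin oxidation of the secondary cyclopropyl carbinol to the spiro[2.4] ketone under near-neutral conditions that leave the alkenes, cyclopropane and lactone untouched.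

**Step 7**
Reactants: 9 spirocyclopropyl ketone
Product: 10 iodoethyl silyl enol ether (lower half)
Conditions: Me3SiI, (Me3Si)2NH (cat.), CH2Cl2, −78 → −20 °C; concentrated under argon and used crude
Reagents that add atoms: iodotrimethylsilane, C[Si](C)(C)I
Why: Silyl iodide homo-conjugate ring opening of a cyclopropyl ketone, in which O-silylation activates the ring and iodide opens either of the two equivalent CH2 groups in an SN2 manner; this fixes the enol ether at C3'=C4' (not toward C2') and unveils the primary iodide two carbons from C4'.

**Step 8**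
Reactants: 7 3α-hydroxy-7-epi-dehydrocostus lactone
Product: 11 7-epi-dehydrozaluzanin C
Conditions: Dess–Martin periodinane, CH2Cl2, 23 °C
Reagents that add atoms: none
Why: Dess–Martin oxidation of the allylic alcohol to the exocyclic enone, which also deactivates the C4=C15 alkene for the next step.

**Step 9**
Reactants: 11 7-epi-dehydrozaluzanin C
Product: 13 14-nor-3,10-diketone, via secondary ozonide 12 (not isolated)
Conditions: O3 (1.0 equiv), CH2Cl2, −78 °C; then Me2S, −78 → 23 °C
Reagents that add atoms: ozone, [O-][O+]=O
Why: Criegee ozonolysis should be chemoselective for C10=C14, the only electron-rich alkene (C4=C15 and C11=C13 are conjugated to carbonyl groups), and reduction of the ozonide excises C14 as formaldehyde without touching C1 or C5.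

**Step 10**
Reactants: 13 14-nor-3,10-diketone
Product: 14 ene-dione
Conditions: SeO2, t-BuOH, 80 °C
Reagents that add atoms: none
Why: SeO2 dehydrogenation of a 1,4-diketone to the 2-ene-1,4-dione (α-selenation of the C3 ketone at C2, then elimination with H-1), which makes C2 the less hindered β-carbon of the C10 enone.

**Step 11**
Reactants: 14 ene-dione
Product: 16 C10 enol triflate, via lithium enolate 15 (not isolated)
Conditions: LiBH(s-Bu)3 (1.0 equiv), THF, −78 °C; then N-(5-chloro-2-pyridyl)bis(trifluoromethanesulfonimide), −78 → −20 °C
Reagents that add atoms: N-(5-chloro-2-pyridyl)bis(trifluoromethanesulfonimide), Clc1ccc(N(S(=O)(=O)C(F)(F)F)S(=O)(=O)C(F)(F)F)nc1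
Why: Conjugate reduction with enolate trapping, in which the hindered borohydride should add to the doubly activated ene-dione at its CH terminus C2 faster than to the simple enone or the lactone methylene, and the resulting C10 lithium enolate is O-triflated in situ, so the C1=C10 regiochemistry is fixed by the mechanism.

**Step 12**
Reactants: 16 C10 enol triflate
Product: 17 2,3-dione enol triflate (upper half)
Conditions: SeO2, 1,4-dioxane, 70 °C; used crude
Reagents that add atoms: selenium dioxide, O=[Se]=O
Why: Riley oxidation of the C2 methylene, activated by both the C3 ketone and the allylic C1=C10 bond, to a ketone; the resulting 2,3-dione cannot enolise (C1 and C4 are sp2) and stays a free, electrophilic C2 carbonyl.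

**Step 13**
Reactants: 10 iodoethyl silyl enol ether (lower half); 17 2,3-dione enol triflate (upper half)
Product: 21 target CNP0269880.1, via alkylzinc iodide 18 (not isolated), via seco-dimer 19 (not isolated), via silyl ether 20 (not isolated)
Conditions: 10, Zn dust (Me3SiCl-activated), LiCl, THF, 30 °C; then 17, Pd2(dba)3 (2.5 mol%), SPhos (10 mol%), THF, 0 → 23 °C; then 40 °C; aq. citric acid
Reagents that add atoms: none
Why: Zinc inserts into the primary C–I bond of 10, zerovalent palladium adds to the C10–OTf bond of 17 and, after transmetalation and reductive elimination, joins C14 to C10; the tethered trimethylsilyl enol ether then adds through C4' to the C2 carbonyl of the α-diketone, activated by chelation to the divalent zinc salts formed in the coupling, and the C2 silyl ether is cleaved on work-up. The closest known reaction types are the Negishi coupling of functionalised alkylzinc iodides with enol triflates of β-dicarbonyl compounds and the Lewis acid-mediated Mukaiyama aldol addition to 1,2-diketones, here run in one flask. The only ring closed is the cyclohexene, by a 6-(enolexo)-exo-trig aldol closure onto C2; closure onto the C3 carbonyl would need a bridged seven-membered ring, and closure through C2' is excluded because the enol ether regiochemistry was fixed in step 7. C4' (R) should be set by approach of C2 to the convex α face of the cyclopentene enol ether, cis to H-1' and H-5' and away from the seven-membered ring on the β face. C2 (S) should be set by a half-chair transition state with an open, antiperiplanar arrangement of enol ether and carbonyl in which the bulky C5' branch of the spiro ring is equatorial and C3' axial, which requires bond formation on the β face of ring A and leaves the hydroxyl α. The step needs coupling at the triflate in the presence of several carbonyl groups and Michael acceptors, which the low nucleophilicity of the alkylzinc iodide and fast palladium catalysis at 0 °C should secure, and an intermolecular aldol at C2 before coupling would converge on the same ring.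

**Compound list**

1 | dehydrocostus lactone, (1R,5R,6S,7S)-guaia-4(15),10(14),11(13)-trien-12,6-olide (trans-fused lactone; H-1α, H-5α, H-6β, H-7α) | C=C1CC[C@H]2C(=C)CC[C@H]3C(=C)C(=O)O[C@@H]3[C@H]21 | starting material
2 | 11α,13-epoxide of dehydrocostus lactone (spiro-epoxide, oxygen syn to H-7) | C=C1CC[C@H]2C(=C)CC[C@H]3[C@@]4(CO4)C(=O)O[C@@H]3[C@H]21 | intermediate
3 | 13-hydroxyguaia-4(15),7(11),10(14)-trien-12,6-olide (H-1α, H-5α, H-6β; 2-(hydroxymethyl)butenolide) | C=C1CC[C@H]2C(=C)CCC3=C(CO)C(=O)O[C@@H]3[C@H]21 | intermediate
4 | sulfonylhydrazide adduct: C13–N(NH2)SO2(2-nitrophenyl) derivative of 3 | C=C1CC[C@H]2C(=C)CCC3=C(CN(N)S(=O)(=O)c4ccccc4[N+](=O)[O-])C(=O)O[C@@H]3[C@H]21 | intermediate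
5 | allylic diazene: C13–N=NH derivative of 3 | C=C1CC[C@H]2C(=C)CCC3=C(CN=N)C(=O)O[C@@H]3[C@H]21 | intermediate
6 | 7-epi-dehydrocostus lactone, (1R,5R,6S,7R) (cis-fused lactone; H-6β, H-7β) | C=C1CC[C@H]2C(=C)CC[C@@H]3C(=C)C(=O)O[C@@H]3[C@H]21 | intermediate
7 | 3α-hydroxy-7-epi-dehydrocostus lactone (either C3 epimer serves) | C=C1[C@H](O)C[C@H]2C(=C)CC[C@@H]3C(=C)C(=O)O[C@@H]3[C@H]21 | intermediate
8 | spirocyclopropyl carbinol: 7 with C4'=C15' turned into a cyclopropane spiro-fused at C4' | C1CC12[C@H](O)C[C@H]3C(=C)CC[C@@H]4C(=C)C(=O)O[C@@H]4[C@H]32 | intermediate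
9 | spirocyclopropyl ketone (C3' ketone of 8) | C1CC12C(=O)C[C@H]3C(=C)CC[C@@H]4C(=C)C(=O)O[C@@H]4[C@H]32 | intermediate
10 | iodoethyl silyl enol ether (lower half): C3'(OSiMe3)=C4' enol ether with a 2-iodoethyl group on C4'; H-1'α, H-5'α, H-6'β, H-7'β | ICCC1=C(O[Si](C)(C)C)C[C@H]2C(=C)CC[C@@H]3C(=C)C(=O)O[C@@H]3[C@H]21 | intermediate
11 | 7-epi-dehydrozaluzanin C (3-oxo-7-epi-dehydrocostus lactone) | C=C1C(=O)C[C@H]2C(=C)CC[C@@H]3C(=C)C(=O)O[C@@H]3[C@H]21 | intermediate
12 | secondary ozonide of 11: 1,2,4-trioxolane spiro-fused at C10 (both spiro epimers) | C=C1C(=O)C[C@H]2C3(OCOO3)CC[C@@H]4C(=C)C(=O)O[C@@H]4[C@H]21 | intermediate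
13 | 14-nor-3,10-diketone: 3,10-dioxo-14-norguaia-4(15),11(13)-dien-12,6-olide (H-1α, H-5α, H-6β, H-7β) | C=C1C(=O)C[C@H]2C(=O)CC[C@@H]3C(=C)C(=O)O[C@@H]3[C@H]21 | intermediate
14 | ene-dione: 3,10-dioxo-14-norguaia-1,4(15),11(13)-trien-12,6-olide (H-5α, H-6β, H-7β) | C=C1C(=O)C=C2C(=O)CC[C@@H]3C(=C)C(=O)O[C@@H]3[C@H]21 | intermediate
15 | lithium enolate: C1=C10–OLi, C2 methylene, C3 ketone | C=C1C(=O)CC2=C([O-])CC[C@@H]3C(=C)C(=O)O[C@@H]3[C@H]21.[Li+] | intermediate
16 | C10 enol triflate: 3-oxo-10-(trifluoromethylsulfonyloxy)-14-norguaia-1(10),4(15),11(13)-trien-12,6-olide | C=C1C(=O)CC2=C(OS(=O)(=O)C(F)(F)F)CC[C@@H]3C(=C)C(=O)O[C@@H]3[C@H]21 | intermediate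
17 | 2,3-dione enol triflate (upper half): 2,3-dioxo-10-(trifluoromethylsulfonyloxy)-14-norguaia-1(10),4(15),11(13)-trien-12,6-olide | C=C1C(=O)C(=O)C2=C(OS(=O)(=O)C(F)(F)F)CC[C@@H]3C(=C)C(=O)O[C@@H]3[C@H]21 | intermediate
18 | alkylzinc iodide of 10 (C14–ZnI) | I[Zn]CCC1=C(O[Si](C)(C)C)C[C@H]2C(=C)CC[C@@H]3C(=C)C(=O)O[C@@H]3[C@H]21 | intermediate
19 | seco-dimer: C10–C14 coupled 2,3-dione carrying the C3'=C4' silyl enol ether | C=C1C(=O)C(=O)C2=C(CCC4=C(O[Si](C)(C)C)C[C@H]5C(=C)CC[C@@H]6C(=C)C(=O)O[C@@H]6[C@H]54)CC[C@@H]3C(=C)C(=O)O[C@@H]3[C@H]21 | intermediate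
20 | silyl ether: C2 O-trimethylsilyl ether of the target | C=C1C(=O)[C@]2(O[Si](C)(C)C)C3=C(CC[C@@H]4C(=C)C(=O)O[C@@H]4[C@@H]13)CC[C@]21C(=O)C[C@H]2C(=C)CC[C@@H]3C(=C)C(=O)O[C@@H]3[C@H]21 | intermediate
21 | target CNP0269880.1 (2S, 4'R; C2 hydroxyl α on ring A; C2 on the α face of the spiro cyclopentanone) | C=C1C(=O)[C@]2(O)C3=C(CC[C@@H]4C(=C)C(=O)O[C@@H]4[C@@H]13)CC[C@]21C(=O)C[C@H]2C(=C)CC[C@@H]3C(=C)C(=O)O[C@@H]3[C@H]21 | target

**Step count and risks**

Total step count: 13. Longest linear sequence: 10 steps (steps 1, 2, 3, 4, 8, 9, 10, 11, 12, 13); the lower half joins after steps 5–7.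

Steps most likely to fail:

Step 13. The silyl enol ether may react intermolecularly at the wrong carbonyl (C3) or at a Michael acceptor before coupling, the alkylzinc may be protonated, or the aldol closure may show poor facial discrimination at C2. The fallback sets out from 10 and 17 and comes back at 21. Mild acidic hydrolysis of 10 (aq. citric acid, THF) should give the γ-iodo ketone F1 as a mixture of C4' epimers. Zinc insertion gives its alkylzinc iodide F2, and Negishi coupling with 17 should give the isolable seco-triketone F3. A separate, reversible aldol cyclisation by soft enolisation (MgBr2·OEt2, Et3N, CH2Cl2) would then run under thermodynamic control, in which both C4' epimers converge through the enolate on the isomer with the C5' branch equatorial, that is 21.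

Step 2. The aluminium amide may attack the lactone carbonyl or transfer an ethyl group, and an epoxide epimer lacking a syn H-7 would not eliminate. The fallback sets out from 2 and comes back at 6, bypassing step 3 as well. MgBr2·OEt2 should open the epoxide at the primary C13 to the bromohydrin F4. Syn-dehydration of the tertiary alcohol toward H-7 with methyl N-(triethylammoniosulfonyl)carbamate should give the allylic bromide F5. Zinc dust in THF/aq. NH4Cl would form the allylzinc bromide F6, which is protonated at C7 with allylic transposition on the open β face to give 6.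

Step 11. The hydride may add to the exocyclic enone or the lactone methylene instead of the ene-dione, or the lithium enolate may equilibrate toward C3 before triflation. The fallback sets out from 14 and comes back at 16, separating reduction from triflation. Catalytic 1,4-hydrosilylation (Et3SiH, RhCl(PPh3)3, benzene, 23 °C) should give the isolable triethylsilyl enol ether F7 with the C1=C10 regiochemistry. Fluoride-induced triflation (Bu4N Ph3SiF2, PhNTf2, THF, 0 °C) then gives 16.

**Further compounds**

F1 | step 13 | γ-iodo ketone (C4' epimers) from hydrolysis of 10 | ICCC1C(=O)C[C@H]2C(=C)CC[C@@H]3C(=C)C(=O)O[C@@H]3[C@H]21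
F2 | step 13 | alkylzinc iodide of F1 | I[Zn]CCC1C(=O)C[C@H]2C(=C)CC[C@@H]3C(=C)C(=O)O[C@@H]3[C@H]21
F3 | step 13 | seco-triketone (C10–C14 coupled 2,3-dione with free C3' ketone) | C=C1C(=O)C(=O)C2=C(CCC4C(=O)C[C@H]5C(=C)CC[C@@H]6C(=C)C(=O)O[C@@H]6[C@H]54)CC[C@@H]3C(=C)C(=O)O[C@@H]3[C@H]21
F4 | step 2 | 13-bromo-11α-hydroxy bromohydrin | C=C1CC[C@H]2C(=C)CC[C@H]3[C@@](O)(CBr)C(=O)O[C@@H]3[C@H]21
F5 | step 2 | 13-bromo-7(11)-butenolide (allylic bromide) | C=C1CC[C@H]2C(=C)CCC3=C(CBr)C(=O)O[C@@H]3[C@H]21
F6 | step 2 | allylzinc bromide of F5 | C=C1CC[C@H]2C(=C)CCC3=C(C[Zn]Br)C(=O)O[C@@H]3[C@H]21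
F7 | step 11 | C10 triethylsilyl enol ether | C=C1C(=O)CC2=C(O[Si](CC)(CC)CC)CC[C@@H]3C(=C)C(=O)O[C@@H]3[C@H]21
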